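**Retrosynthetic overview**
1. The target is a ten-membered carbocycle (both ring alkenes cis within the ring) fused trans to an α-methylene-γ-butyrolactone; the last operations are C15 desilylation and O-methylation of the C9 hydroxyl of macrocycle 29.
2. Key disconnection C9–C10: inside the ten-membered ring the unit O=C14–C10(=C1)–C9–O is a β-oxygenated α-alkylidene aldehyde, so C10 is the central carbon of an allenolate that a 1,3-oxygen shift unmasks from a C1 ethynyl carbinol (C1–C10≡C14–H); C2 and C9 are cis on C1=C10, as a tethered delivery requires. This leads back to the acyclic ynol aldehyde 26.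
3. 26 comes from an E-selective Wittig reaction (C4=C5) between lactone aldehyde 22 and the α-formyl ylide 9, which carries C1–C4, C10, C14 and C15.
4. 22 comes from an anti cross-aldol (C7–C8; the acceptor also brings C9 as a masked aldehyde), Felkin addition of a formyl anion equivalent (C5–C6) with lactonisation, and α-methylenation.
5. Ring order: γ-lactone first (step 9), ten-membered carbocycle second (step 19).

Key step: step 19

Remark on the chemistry (assumption): locants C1–C15 are germacranolide locants (lactone C12(=O)–O–C6, ring fusion C7, ester on C8, methoxy on C9, aldehyde carbon C14 on C10, hydroxymethyl carbon C15 on C4, exocyclic methylene C13 on C11). CIP descriptors in names are those of the compound named; 1, 2, 10 and 11 are taken as commercial.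

**Route**

Step 1
Reactants: 1 4-chlorobutanoyl chloride; 2 bis(trimethylsilyl)acetylene
Product: 3 6-chloro-1-(trimethylsilyl)hex-1-yn-3-one
Conditions: AlCl3, CH2Cl2, 0 °C
Reagents that add atoms: none
Why: Friedel–Crafts-type acylation of the bis-silyl alkyne with ipso-desilylation should give the alkynyl ketone at one terminus only.

Step 2
Reactants: 3 6-chloro-1-(trimethylsilyl)hex-1-yn-3-one
Product: 4 (3R)-6-chloro-1-(trimethylsilyl)hex-1-yn-3-ol
Conditions: Ru[(R,R)-TsNCH(Ph)CH(Ph)NH](p-cymene) (1 mol %), i-PrOH, 25 °C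
Reagents that add atoms: none
Why: Noyori-type asymmetric transfer hydrogenation of an alkynyl ketone, in which the alkynyl group takes the place of aryl in the CH/π-organised transition state, should set the C1 carbinol as R with the (R,R)-ligand.

Step 3
Reactants: 4 (3R)-6-chloro-1-(trimethylsilyl)hex-1-yn-3-ol
Product: 5 (3R)-3-[(tert-butyldimethylsilyl)oxy]-6-chloro-1-(trimethylsilyl)hex-1-yne
Conditions: TBSCl, imidazole, DMF, 25 °C
Reagents that add atoms: tert-butyldimethylsilyl chloride, CC(C)(C)[Si](C)(C)Cl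
Why: Standard silylation protects the carbinol against the base used for ylide formation without touching the stereocentre.

Step 4
Reactants: 5 (3R)-3-[(tert-butyldimethylsilyl)oxy]-6-chloro-1-(trimethylsilyl)hex-1-yne
Product: 6 [(4R)-4-[(tert-butyldimethylsilyl)oxy]-6-(trimethylsilyl)hex-5-yn-1-yl]triphenylphosphonium iodide
Conditions: NaI, PPh3, MeCN, reflux
Reagents that add atoms: triphenylphosphine, c1ccc(cc1)P(c1ccccc1)c1ccccc1; sodium iodide, [Na+].[I-]
Why: Finkelstein exchange in the flask followed by SN2 quaternisation of the phosphine at the primary carbon should give the salt.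

Step 5
Reactants: 6 [(4R)-4-[(tert-butyldimethylsilyl)oxy]-6-(trimethylsilyl)hex-5-yn-1-yl]triphenylphosphonium iodide
Product: 8 (5R)-5-[(tert-butyldimethylsilyl)oxy]-2-(triphenylphosphoranylidene)-7-(trimethylsilyl)hept-6-ynal, via phosphonium ylide 7 (not isolated)
Conditions: NaHMDS (2 equiv), THF, −78 °C; HCO2Et, −78 → 25 °C
Reagents that add atoms: ethyl formate, CCOC=O
Why: C-formylation of a non-stabilised phosphorus ylide by a formate ester (acyl transfer, then deprotonation of the acylphosphonium by the second equivalent of base) is the standard entry to α-substituted formyl-stabilised ylides.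

Step 6
Reactants: 8 (5R)-5-[(tert-butyldimethylsilyl)oxy]-2-(triphenylphosphoranylidene)-7-(trimethylsilyl)hept-6-ynal
Product: 9 (5R)-5-hydroxy-2-(triphenylphosphoranylidene)hept-6-ynal
Conditions: TBAF, THF, 0 → 25 °C
Reagents that add atoms: none
Why: Fluoride should cleave both the O–Si and the alkynyl C–Si bond while the formyl-stabilised ylide is inert, so that no hydroxyl or alkyne protecting group enters the main line.

Step 7
Reactants: 10 methyl 4-oxobutanoate; 11 2,2-dimethoxyacetaldehyde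
Product: 12 methyl (3R,4S)-3-formyl-4-hydroxy-5,5-dimethoxypentanoate
Conditions: D-proline (20 mol %), DMF, 4 °C, slow addition of 10 to 11 (2 equiv)
Reagents that add atoms: none
Why: In this proline-catalysed direct cross-aldol the E-enamine of 10 should attack the hydrogen-bonded, practically non-enolising acceptor 11 through the chair-like transition state that gives the anti aldol, D-proline setting C7 (R) and C8 (S).

Step 8
Reactants: 12 methyl (3R,4S)-3-formyl-4-hydroxy-5,5-dimethoxypentanoate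
Product: 13 methyl (3R,4S)-3-formyl-5,5-dimethoxy-4-[(triethylsilyl)oxy]pentanoate
Conditions: TESCl, imidazole, DMF, 0 °C (crude 12 used at once)
Reagents that add atoms: chlorotriethylsilane, CC[Si](Cl)(CC)CC
Why: Silylation of the β-hydroxy aldehyde blocks retro-aldol, dehydration and lactonisation through O8, and the silyl ether cannot eliminate as an acyloxy group would.

Step 9
Reactants: 13 methyl (3R,4S)-3-formyl-5,5-dimethoxy-4-[(triethylsilyl)oxy]pentanoate
Product: 15 (4S,5S)-5-(1,3-dithian-2-yl)-4-[(1S)-2,2-dimethoxy-1-[(triethylsilyl)oxy]ethyl]oxolan-2-one, via lithium alkoxide 14 (not isolated)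
Conditions: 1,3-dithiane, n-BuLi, THF, −30 °C; 13, −78 → 0 °C; aq. NH4Cl
Reagents that add atoms: 1,3-dithiane, C1CSCSC1
Why: Felkin–Anh addition of the formyl anion equivalent to the α-branched aldehyde, reinforced by the 1,3-anti preference of the β-silyloxy group, should set C6 (O6 syn to the C7 branch, anti to O8), and alkoxide 14 then closes the trans γ-lactone on the methyl ester.

Step 10
Reactants: 15 (4S,5S)-5-(1,3-dithian-2-yl)-4-[(1S)-2,2-dimethoxy-1-[(triethylsilyl)oxy]ethyl]oxolan-2-one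
Product: 17 (3R,4S,5S)-5-(1,3-dithian-2-yl)-4-[(1S)-2,2-dimethoxy-1-[(triethylsilyl)oxy]ethyl]-3-(hydroxymethyl)oxolan-2-one, via lithium enolate 16 (not isolated)
Conditions: LDA, THF, −78 °C; CH2O (gas), −78 → −30 °C; aq. NH4Cl
Reagents that add atoms: formaldehyde, C=O
Why: Aldol reaction of the lactone enolate with monomeric formaldehyde, anti to the C7 substituent, introduces C13; the C11 configuration is lost in the next step and is of no consequence.

Step 11
Reactants: 17 (3R,4S,5S)-5-(1,3-dithian-2-yl)-4-[(1S)-2,2-dimethoxy-1-[(triethylsilyl)oxy]ethyl]-3-(hydroxymethyl)oxolan-2-one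
Product: 19 (4S,5S)-5-(1,3-dithian-2-yl)-4-[(1S)-2,2-dimethoxy-1-[(triethylsilyl)oxy]ethyl]-3-methylideneoxolan-2-one, via primary mesylate 18 (not isolated)
Conditions: MsCl, Et3N, CH2Cl2, 0 °C; DBU, 0 → 25 °C
Reagents that add atoms: none
Why: Mesylation followed by E1cB elimination is the classical two-stage α-methylenation of lactones and avoids any S-alkylating or S-oxidising reagent.

Step 12
Reactants: 19 (4S,5S)-5-(1,3-dithian-2-yl)-4-[(1S)-2,2-dimethoxy-1-[(triethylsilyl)oxy]ethyl]-3-methylideneoxolan-2-one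
Product: 20 (4R,5S)-5-(1,3-dithian-2-yl)-4-[(1S)-1-hydroxy-2,2-dimethoxyethyl]-3-methylideneoxolan-2-one
Conditions: HF·pyridine, pyridine, THF, 0 °C
Reagents that add atoms: none
Why: Buffered HF should cleave the secondary triethylsilyl ether and leave the acetal, the dithiane and the methylene lactone untouched.

Step 13
Reactants: 20 (4R,5S)-5-(1,3-dithian-2-yl)-4-[(1S)-1-hydroxy-2,2-dimethoxyethyl]-3-methylideneoxolan-2-one
Product: 21 (1S)-1-[(2S,3R)-2-(1,3-dithian-2-yl)-4-methylidene-5-oxooxolan-3-yl]-2,2-dimethoxyethyl 2-methylprop-2-enoate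
Conditions: methacrylic anhydride, Et3N, DMAP (cat.), CH2Cl2, 0 → 25 °C
Reagents that add atoms: methacrylic anhydride, CC(=C)C(=O)OC(=O)C(C)=C
Why: DMAP-catalysed acylation installs the C8 ester of the target now, when C6 is no longer an aldehyde and β-elimination of the acyloxy group is impossible.

Step 14
Reactants: 21 (1S)-1-[(2S,3R)-2-(1,3-dithian-2-yl)-4-methylidene-5-oxooxolan-3-yl]-2,2-dimethoxyethyl 2-methylprop-2-enoate
Product: 22 (1S)-1-[(2S,3S)-2-formyl-4-methylidene-5-oxooxolan-3-yl]-2,2-dimethoxyethyl 2-methylprop-2-enoate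
Conditions: MeI, CaCO3, MeCN/H2O (9:1), 40 °C
Reagents that add atoms: water, O
Why: S-methylation and hydrolysis of the dithioacetal under carbonate-buffered conditions should free the C5 aldehyde without opening the dimethyl acetal or epimerising C6.

Step 15
Reactants: 22 (1S)-1-[(2S,3S)-2-formyl-4-methylidene-5-oxooxolan-3-yl]-2,2-dimethoxyethyl 2-methylprop-2-enoate; 9 (5R)-5-hydroxy-2-(triphenylphosphoranylidene)hept-6-ynal
Product: 23 (1S)-1-[(2R,3S)-2-[(1E,5R)-2-formyl-5-hydroxyhept-1-en-6-yn-1-yl]-4-methylidene-5-oxooxolan-3-yl]-2,2-dimethoxyethyl 2-methylprop-2-enoate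
Conditions: toluene, 70 °C
Reagents that add atoms: none
Why: Wittig olefination with an α-branched formyl-stabilised ylide is E-selective (C6 trans to the formyl carbon C15, cis to C3), which is the ring-cis geometry of C4=C5, and the weakly basic ylide should spare the acrylate units and the C6 stereocentre.

Step 16
Reactants: 23 (1S)-1-[(2R,3S)-2-[(1E,5R)-2-formyl-5-hydroxyhept-1-en-6-yn-1-yl]-4-methylidene-5-oxooxolan-3-yl]-2,2-dimethoxyethyl 2-methylprop-2-enoate
Product: 24 (1S)-1-[(2R,3S)-2-[(1E,5R)-5-hydroxy-2-(hydroxymethyl)hept-1-en-6-yn-1-yl]-4-methylidene-5-oxooxolan-3-yl]-2,2-dimethoxyethyl 2-methylprop-2-enoate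
Conditions: NaBH4, CeCl3·7H2O, MeOH, −78 °C
Reagents that add atoms: none
Why: Luche reduction should reduce the enal 1,2 much faster than it attacks the lactone, the ester or the methylene lactone by conjugate addition.

Step 17
Reactants: 24 (1S)-1-[(2R,3S)-2-[(1E,5R)-5-hydroxy-2-(hydroxymethyl)hept-1-en-6-yn-1-yl]-4-methylidene-5-oxooxolan-3-yl]-2,2-dimethoxyethyl 2-methylprop-2-enoate
Product: 25 (1S)-1-[(2R,3S)-2-[(1E,5R)-2-{[(tert-butyldiphenylsilyl)oxy]methyl}-5-hydroxyhept-1-en-6-yn-1-yl]-4-methylidene-5-oxooxolan-3-yl]-2,2-dimethoxyethyl 2-methylprop-2-enoate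
Conditions: TBDPSCl (1.05 equiv), imidazole, CH2Cl2, −20 °C
Reagents that add atoms: tert-butyl(chloro)diphenylsilane, CC(C)(C)[Si](Cl)(c1ccccc1)c1ccccc1
Why: The bulky silyl chloride should select the primary allylic hydroxyl over the secondary propargylic one, which must stay free for the key step.

Step 18
Reactants: 25 (1S)-1-[(2R,3S)-2-[(1E,5R)-2-{[(tert-butyldiphenylsilyl)oxy]methyl}-5-hydroxyhept-1-en-6-yn-1-yl]-4-methylidene-5-oxooxolan-3-yl]-2,2-dimethoxyethyl 2-methylprop-2-enoate
Product: 26 (1S)-1-[(2R,3S)-2-[(1E,5R)-2-{[(tert-butyldiphenylsilyl)oxy]methyl}-5-hydroxyhept-1-en-6-yn-1-yl]-4-methylidene-5-oxooxolan-3-yl]-2-oxoethyl 2-methylprop-2-enoate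
Conditions: TFA/H2O (9:1), CH2Cl2, 0 °C
Reagents that add atoms: water, O
Why: Aqueous acid hydrolysis of the dimethyl acetal, slow because of the α-acyloxy group and therefore run in strong acid, should spare the acid-stable tert-butyldiphenylsilyl ether and give the C9 aldehyde, which is used at once.

Step 19
Reactants: 26 (1S)-1-[(2R,3S)-2-[(1E,5R)-2-{[(tert-butyldiphenylsilyl)oxy]methyl}-5-hydroxyhept-1-en-6-yn-1-yl]-4-methylidene-5-oxooxolan-3-yl]-2-oxoethyl 2-methylprop-2-enoate
Product: 29 (6R,7S,8S,9S)-15-[(tert-butyldiphenylsilyl)oxy]-9-hydroxy-8-(methacryloyloxy)-14-oxogermacra-1(10)E,4E,11(13)-trien-12,6-olide (both ring alkenes cis in the ring), via propargyl vanadate 27 (not isolated), via allenyl vanadate 28 (not isolated)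
Conditions: VO(OSiPh3)3 (15 mol %), 4 Å molecular sieves, ClCH2CH2Cl, 80 °C, syringe-pump addition of 26 (final 0.002 M)
Reagents that add atoms: none
Why: Proposed new method: the C1 hydroxyl of 26 should exchange onto the oxovanadium catalyst to give propargyl vanadate 27, a suprafacial [3,3] oxo shift (the Meyer–Schuster manifold) gives vanadium allenoate 28, and its central carbon C10 adds to the vanadium-bound C9 aldehyde through a six-membered closed transition state, after which alkoxide exchange releases 29 and the catalyst. The closest known reaction type is the oxovanadium-catalysed Meyer–Schuster rearrangement of ethynyl carbinols to enals and its intermolecular interception by aldehydes (aldol-type coupling of propargylic alcohols with aldehydes); new here are the intramolecular medium-ring version and the terminal alkyne that delivers an aldehyde. The ten-membered carbocycle closes in a 10-(enolexo)-exo-trig mode, the seven-atom tether C2–C8 delivering the aldehyde to the allenoate lobe syn to C2, so that C2 and C9 end cis on C1=C10 (the E-enal of the target), the reverse of the intermolecular preference for attack anti to the carbinol substituent. The new stereocentre C9 is controlled by relay from C1: the (R)-carbinol gives the (Ra)-allenoate, which holds O–V on one face, and in the closed transition state O9 must lie on that face while allylic 1,3-strain keeps H9 in the alkene plane toward C2, which exposes the Si face of the aldehyde and gives 9S. The step needs aldol over protonation of the allenoate (plain enal) and cyclisation over oligomerisation, which the absence of any other hydroxyl group (C15 is silylated), the molecular sieves and slow addition at high dilution should secure. The two acrylate-type acceptors are not activated by coordination to vanadium and should stay untouched.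

Step 20
Reactants: 29 (6R,7S,8S,9S)-15-[(tert-butyldiphenylsilyl)oxy]-9-hydroxy-8-(methacryloyloxy)-14-oxogermacra-1(10)E,4E,11(13)-trien-12,6-olide
Product: 30 (6R,7S,8S,9S)-15-[(tert-butyldiphenylsilyl)oxy]-9-methoxy-8-(methacryloyloxy)-14-oxogermacra-1(10)E,4E,11(13)-trien-12,6-olide
Conditions: Me3OBF4, 1,8-bis(dimethylamino)naphthalene, 4 Å molecular sieves, CH2Cl2, 0 → 25 °C
Reagents that add atoms: trimethyloxonium tetrafluoroborate, C[O+](C)C.F[B-](F)(F)F
Why: O-methylation with the oxonium salt buffered by a non-nucleophilic base involves no alkoxide, so migration of the neighbouring methacrylate and addition to the Michael acceptors should be avoided, and C9 is untouched.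

Step 21
Reactants: 30 (6R,7S,8S,9S)-15-[(tert-butyldiphenylsilyl)oxy]-9-methoxy-8-(methacryloyloxy)-14-oxogermacra-1(10)E,4E,11(13)-trien-12,6-olide
Product: 31 (6R,7S,8S,9S)-15-hydroxy-9-methoxy-8-(methacryloyloxy)-14-oxogermacra-1(10)E,4E,11(13)-trien-12,6-olide (target)
Conditions: HF·pyridine, pyridine, THF, 0 → 25 °C
Reagents that add atoms: none
Why: Buffered fluoride desilylation of the primary allylic silyl ether is compatible with the enal, the methylene lactone and the ester and should give the target.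

**Compound list**
1 | 4-chlorobutanoyl chloride | ClCCCC(Cl)=O | starting material
2 | bis(trimethylsilyl)acetylene | C[Si](C)(C)C#C[Si](C)(C)C | starting material
3 | 6-chloro-1-(trimethylsilyl)hex-1-yn-3-one | ClCCCC(=O)C#C[Si](C)(C)C | intermediate
4 | (3R)-6-chloro-1-(trimethylsilyl)hex-1-yn-3-ol | ClCCC[C@@H](O)C#C[Si](C)(C)C | intermediate
5 | (3R)-3-[(tert-butyldimethylsilyl)oxy]-6-chloro-1-(trimethylsilyl)hex-1-yne | ClCCC[C@@H](O[Si](C)(C)C(C)(C)C)C#C[Si](C)(C)C | intermediate
6 | [(4R)-4-[(tert-butyldimethylsilyl)oxy]-6-(trimethylsilyl)hex-5-yn-1-yl]triphenylphosphonium iodide | [I-].C(CC[C@@H](O[Si](C)(C)C(C)(C)C)C#C[Si](C)(C)C)[P+](c1ccccc1)(c1ccccc1)c1ccccc1 | intermediate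
7 | [(4R)-4-[(tert-butyldimethylsilyl)oxy]-6-(trimethylsilyl)hex-5-yn-1-ylidene]triphenylphosphorane (not isolated) | C(CC[C@@H](O[Si](C)(C)C(C)(C)C)C#C[Si](C)(C)C)=P(c1ccccc1)(c1ccccc1)c1ccccc1 | intermediate
8 | (5R)-5-[(tert-butyldimethylsilyl)oxy]-2-(triphenylphosphoranylidene)-7-(trimethylsilyl)hept-6-ynal | O=CC(CC[C@@H](O[Si](C)(C)C(C)(C)C)C#C[Si](C)(C)C)=P(c1ccccc1)(c1ccccc1)c1ccccc1 | intermediate
9 | (5R)-5-hydroxy-2-(triphenylphosphoranylidene)hept-6-ynal | O=CC(CC[C@@H](O)C#C)=P(c1ccccc1)(c1ccccc1)c1ccccc1 | intermediate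
10 | methyl 4-oxobutanoate | O=CCCC(=O)OC | starting material
11 | 2,2-dimethoxyacetaldehyde | COC(OC)C=O | starting material
12 | methyl (3R,4S)-3-formyl-4-hydroxy-5,5-dimethoxypentanoate | O=C[C@H](CC(=O)OC)[C@H](O)C(OC)OC | intermediate
13 | methyl (3R,4S)-3-formyl-5,5-dimethoxy-4-[(triethylsilyl)oxy]pentanoate | O=C[C@H](CC(=O)OC)[C@H](O[Si](CC)(CC)CC)C(OC)OC | intermediate
14 | lithium alkoxide from addition of 2-lithio-1,3-dithiane to the formyl group of 13 (C6 configured as in 15; not isolated) | [Li+].COC(OC)[C@@H](O[Si](CC)(CC)CC)[C@@H](CC(=O)OC)[C@H]([O-])C1SCCCS1 | intermediate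
15 | (4S,5S)-5-(1,3-dithian-2-yl)-4-[(1S)-2,2-dimethoxy-1-[(triethylsilyl)oxy]ethyl]oxolan-2-one | COC(OC)[C@@H](O[Si](CC)(CC)CC)[C@H]1CC(=O)O[C@@H]1C2SCCCS2 | intermediate
16 | lithium enolate of lactone 15 (not isolated) | [Li+].COC(OC)[C@@H](O[Si](CC)(CC)CC)[C@H]1C=C([O-])O[C@@H]1C2SCCCS2 | intermediate
17 | (3R,4S,5S)-5-(1,3-dithian-2-yl)-4-[(1S)-2,2-dimethoxy-1-[(triethylsilyl)oxy]ethyl]-3-(hydroxymethyl)oxolan-2-one (expected major C3 epimer) | COC(OC)[C@@H](O[Si](CC)(CC)CC)[C@H]1[C@H](CO)C(=O)O[C@@H]1C2SCCCS2 | intermediate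
18 | methanesulfonate of the primary alcohol of 17 (not isolated) | COC(OC)[C@@H](O[Si](CC)(CC)CC)[C@H]1[C@H](COS(C)(=O)=O)C(=O)O[C@@H]1C2SCCCS2 | intermediate
19 | (4S,5S)-5-(1,3-dithian-2-yl)-4-[(1S)-2,2-dimethoxy-1-[(triethylsilyl)oxy]ethyl]-3-methylideneoxolan-2-one | COC(OC)[C@@H](O[Si](CC)(CC)CC)[C@H]1C(=C)C(=O)O[C@@H]1C2SCCCS2 | intermediate
20 | (4R,5S)-5-(1,3-dithian-2-yl)-4-[(1S)-1-hydroxy-2,2-dimethoxyethyl]-3-methylideneoxolan-2-one | COC(OC)[C@@H](O)[C@H]1C(=C)C(=O)O[C@@H]1C2SCCCS2 | intermediate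
21 | (1S)-1-[(2S,3R)-2-(1,3-dithian-2-yl)-4-methylidene-5-oxooxolan-3-yl]-2,2-dimethoxyethyl 2-methylprop-2-enoate | COC(OC)[C@@H](OC(=O)C(C)=C)[C@H]1C(=C)C(=O)O[C@@H]1C2SCCCS2 | intermediate
22 | (1S)-1-[(2S,3S)-2-formyl-4-methylidene-5-oxooxolan-3-yl]-2,2-dimethoxyethyl 2-methylprop-2-enoate | COC(OC)[C@@H](OC(=O)C(C)=C)[C@H]1C(=C)C(=O)O[C@@H]1C=O | intermediate
23 | (1S)-1-[(2R,3S)-2-[(1E,5R)-2-formyl-5-hydroxyhept-1-en-6-yn-1-yl]-4-methylidene-5-oxooxolan-3-yl]-2,2-dimethoxyethyl 2-methylprop-2-enoate | COC(OC)[C@@H](OC(=O)C(C)=C)[C@H]1C(=C)C(=O)O[C@@H]1/C=C(/C=O)CC[C@@H](O)C#C | intermediate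
24 | (1S)-1-[(2R,3S)-2-[(1E,5R)-5-hydroxy-2-(hydroxymethyl)hept-1-en-6-yn-1-yl]-4-methylidene-5-oxooxolan-3-yl]-2,2-dimethoxyethyl 2-methylprop-2-enoate | COC(OC)[C@@H](OC(=O)C(C)=C)[C@H]1C(=C)C(=O)O[C@@H]1/C=C(/CO)CC[C@@H](O)C#C | intermediate
25 | (1S)-1-[(2R,3S)-2-[(1E,5R)-2-{[(tert-butyldiphenylsilyl)oxy]methyl}-5-hydroxyhept-1-en-6-yn-1-yl]-4-methylidene-5-oxooxolan-3-yl]-2,2-dimethoxyethyl 2-methylprop-2-enoate | COC(OC)[C@@H](OC(=O)C(C)=C)[C@H]1C(=C)C(=O)O[C@@H]1/C=C(/CO[Si](c2ccccc2)(c2ccccc2)C(C)(C)C)CC[C@@H](O)C#C | intermediate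
26 | (1S)-1-[(2R,3S)-2-[(1E,5R)-2-{[(tert-butyldiphenylsilyl)oxy]methyl}-5-hydroxyhept-1-en-6-yn-1-yl]-4-methylidene-5-oxooxolan-3-yl]-2-oxoethyl 2-methylprop-2-enoate | O=C[C@@H](OC(=O)C(C)=C)[C@H]1C(=C)C(=O)O[C@@H]1/C=C(/CO[Si](c2ccccc2)(c2ccccc2)C(C)(C)C)CC[C@@H](O)C#C | intermediate
27 | propargyl vanadate: bis(triphenylsilyl) oxovanadate ester on the C1 oxygen of 26 (not isolated) | O=C[C@@H](OC(=O)C(C)=C)[C@H]1C(=C)C(=O)O[C@@H]1/C=C(/CO[Si](c2ccccc2)(c2ccccc2)C(C)(C)C)CC[C@@H](O[V](=O)(O[Si](c2ccccc2)(c2ccccc2)c2ccccc2)O[Si](c2ccccc2)(c2ccccc2)c2ccccc2)C#C | intermediate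
28 | allenyl vanadate (vanadium allenoate C1H=C10=C14H–O–V; allene axis Ra, not encoded in the SMILES; not isolated) | O=C[C@@H](OC(=O)C(C)=C)[C@H]1C(=C)C(=O)O[C@@H]1/C=C(/CO[Si](c2ccccc2)(c2ccccc2)C(C)(C)C)CCC=C=CO[V](=O)(O[Si](c2ccccc2)(c2ccccc2)c2ccccc2)O[Si](c2ccccc2)(c2ccccc2)c2ccccc2 | intermediate
29 | (6R,7S,8S,9S)-15-[(tert-butyldiphenylsilyl)oxy]-9-hydroxy-8-(methacryloyloxy)-14-oxogermacra-1(10)E,4E,11(13)-trien-12,6-olide | C=C(C)C(=O)O[C@H]1[C@H]2C(=C)C(=O)O[C@@H]2/C=C(/CO[Si](c3ccccc3)(c3ccccc3)C(C)(C)C)CC/C=C(/C=O)[C@@H]1O | intermediate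
30 | (6R,7S,8S,9S)-15-[(tert-butyldiphenylsilyl)oxy]-9-methoxy-8-(methacryloyloxy)-14-oxogermacra-1(10)E,4E,11(13)-trien-12,6-olide | C=C(C)C(=O)O[C@H]1[C@H]2C(=C)C(=O)O[C@@H]2/C=C(/CO[Si](c3ccccc3)(c3ccccc3)C(C)(C)C)CC/C=C(/C=O)[C@@H]1OC | intermediate
31 | (6R,7S,8S,9S)-15-hydroxy-9-methoxy-8-(methacryloyloxy)-14-oxogermacra-1(10)E,4E,11(13)-trien-12,6-olide, CNP0114830.1 | C=C(C)C(=O)O[C@H]1[C@H]2C(=C)C(=O)O[C@@H]2/C=C(/CO)CC/C=C(/C=O)[C@@H]1OC | target

**Step count**
Total: 21 steps. Longest linear sequence: 15 steps (steps 7–21, from 10 and 11 to 31); the ylide branch (steps 1–6) joins at step 15.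

**Steps most likely to fail, each with a fallback**

Step 19 (proposed new method). Protonation of the vanadium allenoate (plain Meyer–Schuster isomerisation to the enal) or intermolecular aldol may outrun the ten-membered ring closure. Delivery may also reach the wrong aldehyde face, or come anti to C2 and give the ring-trans alkene. The fallback uses known chemistry and forms the same C9–C10 bond by a Nozaki–Hiyama–Kishi macrocyclisation; it sets out from 25 and comes back at 29. Gold/molybdenum-catalysed iodo-Meyer–Schuster rearrangement of 25 (Ph3PAuNTf2, MoO2(acac)2, N-iodosuccinimide, CH2Cl2) should give the (Z)-2-iodo enal F1. Luche reduction should give the (Z)-2-iodo allylic alcohol F2, and aqueous TFA the C9 aldehyde F3. Ring closure with CrCl2 and catalytic NiCl2 in DMSO/THF at high dilution, with retention of the alkene geometry, should give the macrocyclic diol F4. Oxidation of the primary allylic alcohol with TEMPO and PhI(OAc)2, which leaves the secondary C9 hydroxyl alone, should give 29. In this variant the C9 configuration rests on substrate control only.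

Step 7. Self-aldol of the donor, low reactivity of the hydrated acceptor, dehydration or O8-lactonisation of the aldol before silylation, and erosion of the anti selectivity are the processes to fear. The fallback sets C8 and C7 in two separate events; it sets out from 11 and comes back at 15. A catalytic asymmetric Mukaiyama acetate aldol of 11 with 1-methoxy-1-(trimethylsilyloxy)ethene (Ti(Oi-Pr)4/BINOL, ligand enantiomer chosen for the 3S alcohol) should give methyl (3S)-3-hydroxy-4,4-dimethoxybutanoate F5. Frater–Seebach alkylation of its dianion (LDA, tert-butyl bromoacetate), anti to the alkoxide, should give the diester F6. Silylation with TESCl gives the silyl ether F7, and DIBAL-H at −78 °C should reduce the methyl ester selectively to the aldehyde F8, the tert-butyl ester analogue of 13. Addition of 2-lithio-1,3-dithiane as in step 9, followed by acid-promoted lactonisation (PPTS, toluene, 60 °C), returns to 15.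

Step 9. Poor facial selectivity at C6 and enolisation of the aldehyde by the basic nucleophile are the risks. The fallback corrects C6 by inversion instead of by face selection; it sets out from 13 and comes back at 15. The addition is quenched at −78 °C with acetic acid so that the open hydroxy esters can be separated. The C6-epimeric hydroxy ester F9 is inverted by Mitsunobu esterification (4-nitrobenzoic acid, PPh3, DIAD) to the 4-nitrobenzoate F10. K2CO3 in methanol then cleaves the benzoate and the liberated alkoxide closes the lactone to 15, so that both epimers end in the same compound.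

Further compounds
F1 | step 19 | (1S)-1-[(2R,3S)-2-[(1E,5Z)-2-{[(tert-butyldiphenylsilyl)oxy]methyl}-6-iodo-7-oxohepta-1,5-dien-1-yl]-4-methylidene-5-oxooxolan-3-yl]-2,2-dimethoxyethyl 2-methylprop-2-enoate | COC(OC)[C@@H](OC(=O)C(C)=C)[C@H]1C(=C)C(=O)O[C@@H]1/C=C(/CO[Si](c2ccccc2)(c2ccccc2)C(C)(C)C)CC/C=C(/C=O)I
F2 | step 19 | (1S)-1-[(2R,3S)-2-[(1E,5Z)-2-{[(tert-butyldiphenylsilyl)oxy]methyl}-7-hydroxy-6-iodohepta-1,5-dien-1-yl]-4-methylidene-5-oxooxolan-3-yl]-2,2-dimethoxyethyl 2-methylprop-2-enoate | COC(OC)[C@@H](OC(=O)C(C)=C)[C@H]1C(=C)C(=O)O[C@@H]1/C=C(/CO[Si](c2ccccc2)(c2ccccc2)C(C)(C)C)CC/C=C(/CO)I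
F3 | step 19 | (1S)-1-[(2R,3S)-2-[(1E,5Z)-2-{[(tert-butyldiphenylsilyl)oxy]methyl}-7-hydroxy-6-iodohepta-1,5-dien-1-yl]-4-methylidene-5-oxooxolan-3-yl]-2-oxoethyl 2-methylprop-2-enoate | O=C[C@@H](OC(=O)C(C)=C)[C@H]1C(=C)C(=O)O[C@@H]1/C=C(/CO[Si](c2ccccc2)(c2ccccc2)C(C)(C)C)CC/C=C(/CO)I
F4 | step 19 | (6R,7S,8S,9S)-15-[(tert-butyldiphenylsilyl)oxy]-9,14-dihydroxy-8-(methacryloyloxy)germacra-1(10),4,11(13)-trien-12,6-olide (both ring alkenes cis in the ring) | C=C(C)C(=O)O[C@H]1[C@H]2C(=C)C(=O)O[C@@H]2/C=C(/CO[Si](c3ccccc3)(c3ccccc3)C(C)(C)C)CC/C=C(/CO)[C@@H]1O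
F5 | step 7 | methyl (3S)-3-hydroxy-4,4-dimethoxybutanoate | COC(=O)C[C@H](O)C(OC)OC
F6 | step 7 | 4-tert-butyl 1-methyl (2R)-2-[(1S)-1-hydroxy-2,2-dimethoxyethyl]butanedioate | COC(=O)[C@H](CC(=O)OC(C)(C)C)[C@H](O)C(OC)OC
F7 | step 7 | 4-tert-butyl 1-methyl (2R)-2-[(1S)-2,2-dimethoxy-1-[(triethylsilyl)oxy]ethyl]butanedioate | COC(=O)[C@H](CC(=O)OC(C)(C)C)[C@H](O[Si](CC)(CC)CC)C(OC)OC
F8 | step 7 | tert-butyl (3R,4S)-3-formyl-5,5-dimethoxy-4-[(triethylsilyl)oxy]pentanoate | O=C[C@H](CC(=O)OC(C)(C)C)[C@H](O[Si](CC)(CC)CC)C(OC)OC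
F9 | step 9 | C6-epimeric hydroxy ester: methyl 3-[(1,3-dithian-2-yl)(hydroxy)methyl]-5,5-dimethoxy-4-[(triethylsilyl)oxy]pentanoate with the carbinol carbon of opposite configuration to that in 14 | COC(OC)[C@@H](O[Si](CC)(CC)CC)[C@@H](CC(=O)OC)[C@@H](O)C1SCCCS1
F10 | step 9 | 4-nitrobenzoate of the inverted carbinol (C6 configured as in 15) | COC(OC)[C@@H](O[Si](CC)(CC)CC)[C@@H](CC(=O)OC)[C@H](OC(=O)c1ccc(cc1)[N+](=O)[O-])C1SCCCS1
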